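**Strategy.** The twelve-carbon acyl chain holds an oxygen-bearing C7 between two CH2 groups and an E C4=C5 alkene, a homoallylic ether that maps, by cutting C6–C7, onto hexanal and the unsubstituted terminus of methyl (3E)-hexa-3,5-dienoate. A chiral nickel–phosphine catalyst with triethylsilane should join the two six-carbon pieces, set the C7 S centre as its silyl ether and shift the diene into the E C4=C5 alkene in one operation, closing no ring. Desilylation, O-methylation and saponification then give the acid. It acylates an amine built from (S)-2-iodo-3,6-dimethylcyclohexenone (ring A, methyl centre from a RAMP hydrazone) by Stille coupling with a silyl-masked chlorovinyl stannane.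

Key step: step 2

Assumption: the sense of induction of the chiral phospholane with a linear aliphatic aldehyde cannot be fixed in advance; the route is written with the ligand antipode that delivers the 7S silyl ether in a trial run.
Assumption: RAMP is taken to direct the α′-methylation as it does for saturated cyclohexanone hydrazones (the antipode SAMP giving R), so that RAMP gives the 6S centre; SAMP is to be used otherwise.
Remark: propargylamine is bought as its Boc derivative 16, so no protection step is needed.

**Step 1**
Reactants: 1 methyl sorbate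
Product: 3 methyl (3E)-hexa-3,5-dienoate, via lithium trienolate 2 (not isolated)
Conditions: LDA (1.1 equiv), THF/DMPU, −78 °C; then AcOH, −78 °C to rt
Reagents that add atoms: none
Why: Deconjugation by kinetic protonation: LDA removes a proton from the terminal methyl group to give the extended trienolate, which is protonated fastest at the α-carbon, and the new C3=C4 bond should be E because the s-trans sorbate is deprotonated (a minor Z isomer would be harmless, since C3 becomes sp3 in step 2).

**Step 2**
Reactants: 4 hexanal, 3 methyl (3E)-hexa-3,5-dienoate, 5 triethylsilane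
Product: 6 methyl (4E,7S)-7-(triethylsilyloxy)dodec-4-enoate
Conditions: Ni(cod)2 (10 mol%), trans-2,5-dimethyl-1-phenylphospholane (20 mol%, enantiomer chosen for the 7S configuration), 5 (3 equiv), THF, 0 °C to rt, slow addition of 3
Reagents that add atoms: none
Why: Zerovalent nickel carrying the chiral phosphine binds hexanal and the terminal C5=C6 alkene of the diene and couples them oxidatively at C6, giving a nickel alkoxide whose carbon arm is a syn η3-allyl over C3–C5; σ-bond metathesis with Et3SiH silylates the oxygen and leaves an allylnickel hydride that reductively eliminates C–H at C3, releasing the E C4=C5 alkene and zerovalent nickel. The closest known reaction type is the nickel-catalysed reductive coupling of 1,3-dienes with aldehydes and hydrosilanes to E homoallylic silyl ethers, including its chiral monophosphine variants. No ring is closed. The new C7 centre is set under catalyst control, the C2-symmetric phospholane on nickel differentiating the two aldehyde faces in the C6–C7 bond-forming event. The step needs aldehyde-face selectivity, bond formation at the unsubstituted diene terminus, hydride delivery to C3 and not C5, and E geometry; the steric bias of the monosubstituted diene directs coupling to C6, and the syn allyl with hydride transfer to its remote, substituted end gives the E 1,4-product. A phosphine is used instead of a carbene because phosphine–nickel catalysts favour the E alkene and need no alkoxide base, which would reconjugate 3 to the sorbate.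

**Step 3**
Reactants: 6 methyl (4E,7S)-7-(triethylsilyloxy)dodec-4-enoate
Product: 7 methyl (4E,7S)-7-hydroxydodec-4-enoate
Conditions: PPTS (0.1 equiv), MeOH, rt
Reagents that add atoms: none
Why: Acid-catalysed methanolysis of a triethylsilyl ether (desilylation) breaks only the O–Si bond, so the C7 configuration, the E alkene and the methyl ester (methanol as solvent) should be untouched.

**Step 4**
Reactants: 7 methyl (4E,7S)-7-hydroxydodec-4-enoate
Product: 8 methyl (4E,7S)-7-methoxydodec-4-enoate
Conditions: Me3OBF4, 1,8-bis(dimethylamino)naphthalene, 4 Å MS, CH2Cl2, rt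
Reagents that add atoms: trimethyloxonium tetrafluoroborate, C[O+](C)C.F[B-](F)(F)F
Why: O-Alkylation of the secondary alcohol by an oxonium salt with a non-nucleophilic proton scavenger avoids an alkoxide and hence ester condensation, and the C7–O bond is not broken, so the configuration is retained.

**Step 5**
Reactants: 8 methyl (4E,7S)-7-methoxydodec-4-enoate
Product: 9 (4E,7S)-7-methoxydodec-4-enoic acid
Conditions: LiOH·H2O, THF/MeOH/H2O, rt; then 1 M HCl to pH 3
Reagents that add atoms: lithium hydroxide, [Li+].[OH-]
Why: Saponification (acyl substitution by hydroxide) of an unhindered methyl ester; the remote methoxy centre and the isolated E alkene are inert to aqueous base.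

**Step 6**
Reactants: 10 3-methylcyclohex-2-en-1-one
Product: 11 (2R)-2-(methoxymethyl)-N-(3-methylcyclohex-2-en-1-ylidene)pyrrolidin-1-amine
Conditions: RAMP (1.05 equiv), TsOH·H2O (cat.), cyclohexane, reflux, Dean–Stark
Reagents that add atoms: (R)-1-amino-2-(methoxymethyl)pyrrolidine (RAMP), COC[C@H]1CCCN1N
Why: Hydrazone condensation at the ketone with azeotropic removal of water; the β-methyl group disfavours conjugate addition of the hydrazine.

**Step 7**
Reactants: 11 (2R)-2-(methoxymethyl)-N-(3-methylcyclohex-2-en-1-ylidene)pyrrolidin-1-amine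
Product: 13 (2R)-N-[(6S)-3,6-dimethylcyclohex-2-en-1-ylidene]-2-(methoxymethyl)pyrrolidin-1-amine, via lithium azaenolate 12 (not isolated)
Conditions: LDA, THF, 0 °C; then MeI, −100 °C to rt
Reagents that add atoms: iodomethane, CI
Why: Enders RAMP hydrazone alkylation: kinetic deprotonation at the α′ CH2 (C6) gives a lithium-chelated azaenolate whose methoxymethylpyrrolidine shields one face, so iodomethane should enter from the other and set C6 as S (auxiliary control).

**Step 8**
Reactants: 13 (2R)-N-[(6S)-3,6-dimethylcyclohex-2-en-1-ylidene]-2-(methoxymethyl)pyrrolidin-1-amine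
Product: 14 (6S)-3,6-dimethylcyclohex-2-en-1-one
Conditions: sat. aq. oxalic acid, Et2O, rt
Reagents that add atoms: water, O
Why: Mild two-phase acidic hydrazone hydrolysis should return the ketone without enolising the α′ stereocentre, and the auxiliary is recovered from the aqueous layer.

**Step 9**
Reactants: 14 (6S)-3,6-dimethylcyclohex-2-en-1-one
Product: 15 (6S)-2-iodo-3,6-dimethylcyclohex-2-en-1-one
Conditions: I2, pyridine/CH2Cl2 (1:1), 0 °C to rt, dark
Reagents that add atoms: iodine, II
Why: α-Iodination of a cyclic enone by conjugate addition of pyridine, iodination of the resulting enolate and elimination (Baylis–Hillman-type addition–elimination) places iodine at C2 only, and the weak base should not epimerise C6.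

**Step 10**
Reactants: 16 tert-butyl N-(prop-2-yn-1-yl)carbamate
Product: 17 tert-butyl N-[(2Z)-2-(tributylstannyl)-3-(trimethylsilyl)prop-2-en-1-yl]carbamate
Conditions: Me3Si–SnBu3 (1.1 equiv), Pd(PPh3)4 (3 mol%), THF, 65 °C
Reagents that add atoms: trimethyl(tributylstannyl)silane, CCCC[Sn](CCCC)(CCCC)[Si](C)(C)C
Why: Palladium-catalysed silylstannation of a terminal alkyne is a syn addition that puts tin on the internal and silicon on the terminal carbon, so Sn and Si end cis (Z), which fixes the later cis relation of ring A and chlorine.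

**Step 11**
Reactants: 15 (6S)-2-iodo-3,6-dimethylcyclohex-2-en-1-one, 17 tert-butyl N-[(2Z)-2-(tributylstannyl)-3-(trimethylsilyl)prop-2-en-1-yl]carbamate
Product: 18 tert-butyl N-[(2E)-2-[(5S)-2,5-dimethyl-6-oxocyclohex-1-en-1-yl]-3-(trimethylsilyl)prop-2-en-1-yl]carbamate
Conditions: Pd2(dba)3 (5 mol%), AsPh3 (20 mol%), CuI (0.5 equiv), NMP, 50 °C
Reagents that add atoms: none
Why: Stille coupling of an α-iodoenone with an alkenylstannane proceeds with retention at the alkenyl carbon, the weakly bound arsine and CuI speeding transmetalation of the hindered internal stannane, while the vinylsilane, the carbamate and the C6 centre are inert under these neutral conditions.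

**Step 12**
Reactants: 18 tert-butyl N-[(2E)-2-[(5S)-2,5-dimethyl-6-oxocyclohex-1-en-1-yl]-3-(trimethylsilyl)prop-2-en-1-yl]carbamate
Product: 19 tert-butyl N-[(2E)-3-chloro-2-[(5S)-2,5-dimethyl-6-oxocyclohex-1-en-1-yl]prop-2-en-1-yl]carbamate
Conditions: NCS (1.2 equiv), DMF, 0 °C to rt, dark
Reagents that add atoms: N-chlorosuccinimide, O=C1CCC(=O)N1Cl
Why: Electrophilic ipso-chlorodesilylation of a vinylsilane: chlorine adds to the silicon-bearing carbon to give a β-silyl-stabilised cation that loses the silyl group after least-motion rotation, so in a polar medium the C–Si bond should be replaced with retention and chlorine ends cis to ring A.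

**Step 13**
Reactants: 19 tert-butyl N-[(2E)-3-chloro-2-[(5S)-2,5-dimethyl-6-oxocyclohex-1-en-1-yl]prop-2-en-1-yl]carbamate
Product: 20 (2E)-3-chloro-2-[(5S)-2,5-dimethyl-6-oxocyclohex-1-en-1-yl]prop-2-en-1-aminium trifluoroacetate
Conditions: TFA/CH2Cl2 (1:4), 0 °C; evaporation with toluene
Reagents that add atoms: trifluoroacetic acid, OC(=O)C(F)(F)F
Why: Acidolytic cleavage of the Boc carbamate leaves the enone and the vinyl chloride intact, and the amine is kept as its salt so that it cannot condense with the ring ketone.

**Step 14**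
Reactants: 9 (4E,7S)-7-methoxydodec-4-enoic acid, 20 (2E)-3-chloro-2-[(5S)-2,5-dimethyl-6-oxocyclohex-1-en-1-yl]prop-2-en-1-aminium trifluoroacetate
Product: 22 (4E,7S)-N-[(2E)-3-chloro-2-[(5S)-2,5-dimethyl-6-oxocyclohex-1-en-1-yl]prop-2-en-1-yl]-7-methoxydodec-4-enamide, via benzotriazolyl ester 21 (not isolated)
Conditions: 9, EDC·HCl, HOBt, CH2Cl2, 0 °C; then 20, iPr2NEt, 0 °C to rt
Reagents that add atoms: none
Why: Carbodiimide amide coupling through the HOBt active ester; the amine is released from its salt only in the presence of the acylating agent, C7 is remote from the activated carboxyl, and the hindered amine base should not enolise C6 at rt.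

**Compound list**
1 | methyl sorbate, methyl (2E,4E)-hexa-2,4-dienoate | C/C=C/C=C/C(=O)OC | starting material
2 | lithium (3E)-1-methoxyhexa-1,3,5-trien-1-olate | C=C/C=C/C=C(OC)O[Li] | intermediate (not isolated)
3 | methyl (3E)-hexa-3,5-dienoate | C=C/C=C/CC(=O)OC | intermediate
4 | hexanal | CCCCCC=O | starting material
5 | triethylsilane | CC[SiH](CC)CC | starting material
6 | methyl (4E,7S)-7-(triethylsilyloxy)dodec-4-enoate | CCCCC[C@@H](C/C=C/CCC(=O)OC)O[Si](CC)(CC)CC | intermediate
7 | methyl (4E,7S)-7-hydroxydodec-4-enoate | CCCCC[C@@H](C/C=C/CCC(=O)OC)O | intermediate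
8 | methyl (4E,7S)-7-methoxydodec-4-enoate | CCCCC[C@@H](C/C=C/CCC(=O)OC)OC | intermediate
9 | (4E,7S)-7-methoxydodec-4-enoic acid | CCCCC[C@@H](C/C=C/CCC(=O)O)OC | intermediate
10 | 3-methylcyclohex-2-en-1-one | CC1=CC(=O)CCC1 | starting material
11 | (2R)-2-(methoxymethyl)-N-(3-methylcyclohex-2-en-1-ylidene)pyrrolidin-1-amine (C=N isomer mixture) | COC[C@H]1CCCN1N=C2C=C(C)CCC2 | intermediate
12 | lithium azaenolate of 11, deprotonated at ring C6 | COC[C@H]1CCCN1N([Li])C2=CCCC(C)=C2 | intermediate (not isolated)
13 | (2R)-N-[(6S)-3,6-dimethylcyclohex-2-en-1-ylidene]-2-(methoxymethyl)pyrrolidin-1-amine | COC[C@H]1CCCN1N=C2C=C(C)CC[C@@H]2C | intermediate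
14 | (6S)-3,6-dimethylcyclohex-2-en-1-one | CC1=CC(=O)[C@@H](C)CC1 | intermediate
15 | (6S)-2-iodo-3,6-dimethylcyclohex-2-en-1-one | IC1=C(C)CC[C@H](C)C1=O | intermediate
16 | tert-butyl N-(prop-2-yn-1-yl)carbamate | CC(C)(C)OC(=O)NCC#C | starting material
17 | tert-butyl N-[(2Z)-2-(tributylstannyl)-3-(trimethylsilyl)prop-2-en-1-yl]carbamate | CC(C)(C)OC(=O)NC/C(=C/[Si](C)(C)C)[Sn](CCCC)(CCCC)CCCC | intermediate
18 | tert-butyl N-[(2E)-2-[(5S)-2,5-dimethyl-6-oxocyclohex-1-en-1-yl]-3-(trimethylsilyl)prop-2-en-1-yl]carbamate | CC(C)(C)OC(=O)NC/C(=C/[Si](C)(C)C)C1=C(C)CC[C@H](C)C1=O | intermediate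
19 | tert-butyl N-[(2E)-3-chloro-2-[(5S)-2,5-dimethyl-6-oxocyclohex-1-en-1-yl]prop-2-en-1-yl]carbamate | CC(C)(C)OC(=O)NC/C(=C/Cl)C1=C(C)CC[C@H](C)C1=O | intermediate
20 | (2E)-3-chloro-2-[(5S)-2,5-dimethyl-6-oxocyclohex-1-en-1-yl]prop-2-en-1-aminium trifluoroacetate | NC/C(=C/Cl)C1=C(C)CC[C@H](C)C1=O.OC(=O)C(F)(F)F | intermediate
21 | 1H-benzotriazol-1-yl (4E,7S)-7-methoxydodec-4-enoate | CCCCC[C@@H](C/C=C/CCC(=O)On1nnc2ccccc12)OC | intermediate (not isolated)
22 | (4E,7S)-N-[(2E)-3-chloro-2-[(5S)-2,5-dimethyl-6-oxocyclohex-1-en-1-yl]prop-2-en-1-yl]-7-methoxydodec-4-enamide | CCCCC[C@@H](C/C=C/CCC(=O)NC/C(=C/Cl)C1=C(C)CC[C@H](C)C1=O)OC | target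

**Step count.** Total: 14 steps (1–5 acid, 6–9 iodoenone, 10 stannane, 11–13 amine, 14 union). Longest linear sequence: 8 steps (6, 7, 8, 9, 11, 12, 13, 14).

**Steps most likely to fail**

1. Step 2. A monodentate phosphine may discriminate the faces of an unbranched aliphatic aldehyde only weakly in an intermolecular coupling; hydride may also be delivered to C5, the diene may oligomerise on nickel, and 3 may reconjugate. The fallback sets out from 4 and rejoins the route at 9. Asymmetric allylboration of hexanal 4 with the Ipc2B(allyl) reagent derived from (−)-α-pinene (Et2O, −78 °C; NaOH/H2O2) should give (4S)-non-1-en-4-ol F1. O-Methylation (Me3OBF4, 1,8-bis(dimethylamino)naphthalene) gives (4S)-4-methoxynon-1-ene F2, and ozonolysis (O3, CH2Cl2, −78 °C; PPh3) gives (3S)-3-methoxyoctanal F3. Vinylmagnesium bromide (THF, −78 °C) gives (5S)-5-methoxydec-1-en-3-ol F4 as a mixture of C3 epimers. Both epimers converge in the Johnson–Claisen rearrangement (MeC(OEt)3, cat. EtCO2H, 140 °C) to ethyl (4E,7S)-7-methoxydodec-4-enoate F5, the chair transition state with an equatorial chain giving the E alkene. Saponification as in step 5 then delivers 9.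

2. Step 11. Transmetalation of the internal stannane, flanked by a cis silyl group, onto the hindered enonyl palladium may be slow, so that protodestannylation, homocoupling or cine substitution compete. The fallback sets out from 17 and rejoins the route at 18. Iododestannylation of 17 (I2, CH2Cl2, 0 °C, retention) gives tert-butyl N-[(2Z)-2-iodo-3-(trimethylsilyl)prop-2-en-1-yl]carbamate F6. Miyaura borylation (B2pin2, PdCl2(dppf), KOAc, dioxane, 80 °C) gives tert-butyl N-[(2E)-2-(4,4,5,5-tetramethyl-1,3,2-dioxaborolan-2-yl)-3-(trimethylsilyl)prop-2-en-1-yl]carbamate F7. Suzuki–Miyaura coupling of F7 with 15 (Pd(PhCN)2Cl2, AsPh3, Ag2O, THF/H2O, rt), in which the smaller, oxide-activated boronate transmetalates more readily, gives 18.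

3. Step 12. The β-silyl cation may be captured by the carbamate oxygen, or chlorine may be delivered by addition–elimination with inversion, so that alkene geometry or the carbamate is lost. The fallback sets out from 16 (with 15) and rejoins the route at 19. Copper-catalysed borylstannylation of 16 (B2pin2, Bu3SnOMe, Cu(OAc)2/PCy3 cat., THF, rt), a syn addition with boron at the terminal carbon, gives tert-butyl N-[(2Z)-3-(4,4,5,5-tetramethyl-1,3,2-dioxaborolan-2-yl)-2-(tributylstannyl)prop-2-en-1-yl]carbamate F8. Stille coupling with 15 under the conditions of step 11 (the boronate is inert without base) gives tert-butyl N-[(2E)-2-[(5S)-2,5-dimethyl-6-oxocyclohex-1-en-1-yl]-3-(4,4,5,5-tetramethyl-1,3,2-dioxaborolan-2-yl)prop-2-en-1-yl]carbamate F9. Chlorodeboronation with CuCl2 (MeOH/H2O, 50 °C), which passes through an alkenylcopper species and not through a carbocation, gives 19 with retention.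

**Further compounds**
F1 | step 2 | (4S)-non-1-en-4-ol | CCCCC[C@@H](CC=C)O
F2 | step 2 | (4S)-4-methoxynon-1-ene | CCCCC[C@@H](CC=C)OC
F3 | step 2 | (3S)-3-methoxyoctanal | CCCCC[C@@H](CC=O)OC
F4 | step 2 | (5S)-5-methoxydec-1-en-3-ol (C3 epimer mixture) | CCCCC[C@@H](CC(O)C=C)OC
F5 | step 2 | ethyl (4E,7S)-7-methoxydodec-4-enoate | CCCCC[C@@H](C/C=C/CCC(=O)OCC)OC
F6 | step 11 | tert-butyl N-[(2Z)-2-iodo-3-(trimethylsilyl)prop-2-en-1-yl]carbamate | CC(C)(C)OC(=O)NC/C(I)=C/[Si](C)(C)C
F7 | step 11 | tert-butyl N-[(2E)-2-(4,4,5,5-tetramethyl-1,3,2-dioxaborolan-2-yl)-3-(trimethylsilyl)prop-2-en-1-yl]carbamate | CC(C)(C)OC(=O)NC/C(=C/[Si](C)(C)C)B1OC(C)(C)C(C)(C)O1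
F8 | step 12 | tert-butyl N-[(2Z)-3-(4,4,5,5-tetramethyl-1,3,2-dioxaborolan-2-yl)-2-(tributylstannyl)prop-2-en-1-yl]carbamate | CC(C)(C)OC(=O)NC/C(=C/B1OC(C)(C)C(C)(C)O1)[Sn](CCCC)(CCCC)CCCC
F9 | step 12 | tert-butyl N-[(2E)-2-[(5S)-2,5-dimethyl-6-oxocyclohex-1-en-1-yl]-3-(4,4,5,5-tetramethyl-1,3,2-dioxaborolan-2-yl)prop-2-en-1-yl]carbamate | CC(C)(C)OC(=O)NC/C(=C/B1OC(C)(C)C(C)(C)O1)C2=C(C)CC[C@H](C)C2=O
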